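**Retrosynthetic overview**

1. Target 15 comes from its 2',4'-bis-MOM ether 14 by mild acid. 14 comes from the 5-O-(1,1-dimethylallyl) ether 12 by an aromatic Claisen rearrangement that moves the allyl unit from O5 to C6 as a prenyl group and frees the 5-hydroxyl.
2. 12 comes from 5-fluoroisoflavone 10 by displacement of the C5 fluoride, which lies peri to the C4 carbonyl, with a tertiary allylic alkoxide.
3. 10 comes from hydroxymethylene ketone 9 by closure of ring C at O1–C8a. The strategy rests on one feature: C5 and C8a of ring A both carry oxygen and both are ortho to C4a, the carbon bearing the C4 carbonyl. Ring A can therefore be bought as a 2,6-difluoro-4-methoxybenzoyl unit whose two equivalent, carbonyl-activated C–F bonds become O1 and then O5.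
4. 9 comes from C-acylation of morpholine enamine 5 (from ester 1 via aldehyde 3 and morpholine 4) with acid chloride 7 (from acid 6), followed by hydrolysis.
5. Rings A and B are bought; ring C is the only ring formed (step 6).

Key step: step 6

Remark: ring B is taken from commercial methyl (2,4-dihydroxyphenyl)acetate, because ester reduction reaches the arylacetaldehyde without an acidic enol ether hydrolysis that aryl MOM ethers tolerate poorly; 9 is drawn as the chelated Z-enol and is assumed to equilibrate freely with its keto aldehyde form.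

**Route**

Step 1
Reactants: 1 methyl (2,4-dihydroxyphenyl)acetate
Product: 2 methyl [2,4-bis(methoxymethoxy)phenyl]acetate
Conditions: MOMCl, iPr2NEt, CH2Cl2, 0 °C → rt
Reagents that add atoms: chloromethyl methyl ether (MOMCl), COCCl
Why: O-alkylation of both phenols by the reactive α-chloro ether under amine base (MOM ether formation) should be clean, since neither hydroxyl is chelated and the ester is inert.

Step 2
Reactants: 2 methyl [2,4-bis(methoxymethoxy)phenyl]acetate
Product: 3 [2,4-bis(methoxymethoxy)phenyl]acetaldehyde
Conditions: iBu2AlH (1.1 equiv), CH2Cl2, −78 °C; MeOH, then aq KNaC4H4O6 (potassium sodium tartrate)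
Reagents that add atoms: none
Why: Partial reduction of an ester with iBu2AlH at low temperature stops at the aluminium hemiacetal, which releases the aldehyde only on work-up; MOM ethers are inert to hydride, and the crude aldehyde is used at once.

Step 3
Reactants: 3 [2,4-bis(methoxymethoxy)phenyl]acetaldehyde; 4 morpholine
Product: 5 (E)-4-{2-[2,4-bis(methoxymethoxy)phenyl]ethenyl}morpholine
Conditions: morpholine (1.5 equiv), 4 Å molecular sieves, toluene, 0 °C → rt; used crude
Reagents that add atoms: none
Why: Enamine formation from an aldehyde and a secondary amine needs no acid here, because the enamine is conjugated with the aryl ring and should form as the E-styryl isomer.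

Step 4
Reactants: 6 2,6-difluoro-4-methoxybenzoic acid
Product: 7 2,6-difluoro-4-methoxybenzoyl chloride
Conditions: (COCl)2, cat. DMF, CH2Cl2, 0 °C → rt
Reagents that add atoms: oxalyl chloride, O=C(Cl)C(=O)Cl
Why: Acid chloride formation through the chloroiminium salt from DMF is standard and is driven by loss of CO, CO2 and HCl.

Step 5
Reactants: 5 (E)-4-{2-[2,4-bis(methoxymethoxy)phenyl]ethenyl}morpholine; 7 2,6-difluoro-4-methoxybenzoyl chloride
Product: 9 (Z)-2-[2,4-bis(methoxymethoxy)phenyl]-1-(2,6-difluoro-4-methoxyphenyl)-3-hydroxyprop-2-en-1-one, via morpholino enaminone 8 (not isolated)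
Conditions: Et3N, CH2Cl2, 0 → 40 °C; then 1 M aq HCl, THF, 0 °C → rt
Reagents that add atoms: water, O
Why: Stork enamine acylation: the aryl-bearing β-carbon of the enamine attacks the aroyl chloride (which has no α-hydrogen, so no ketene can form), Et3N removes the acidic proton to give vinylogous amide 8, and cold dilute acid exchanges morpholine for hydroxyl by addition–elimination to give the chelated enol while the aryl MOM ethers should survive.

Step 6
Reactants: 9 (Z)-2-[2,4-bis(methoxymethoxy)phenyl]-1-(2,6-difluoro-4-methoxyphenyl)-3-hydroxyprop-2-en-1-one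
Product: 10 5-fluoro-7-methoxy-3-[2,4-bis(methoxymethoxy)phenyl]-4H-chromen-4-one (5-fluoro-7-methoxy-2',4'-bis(methoxymethoxy)isoflavone)
Conditions: K2CO3 (2 equiv), dry DMF, 60 °C
Reagents that add atoms: none
Why: K2CO3 deprotonates the chelated enol, and after rotation about the C3–C4 bond the enolate oxygen adds to one fluorine-bearing carbon of ring A (the future C8a); the charge of the σ-adduct is delocalised onto C4a and into the C4 carbonyl, and loss of fluoride restores aromaticity (addition–elimination, SNAr). The closest known reaction type is the Grohe-type cycloaromatisation of ortho-fluoroaroyl enols and enamines to chromones and 4-quinolones, together with the base-mediated closure of 1-(2-fluoroaryl)-1,3-diketones to flavones. Ring C closes as a six-membered ring through oxygen onto an sp2 carbon, a 6-exo-trig closure if the C8a–C8 π bond is counted as the one that opens, which is a favoured mode. No stereocentre is formed. The step needs O- rather than C-attack of the ambident enolate, which ring size secures because attack through C3 would give a four-membered ring; no choice between the fluorines is needed, because the two C–F bonds are related by the mirror plane of the 2,6-difluoro-4-methoxyphenyl group and either closure gives the same product. Carbonate is too poor a nucleophile to displace the second fluoride, which is kept for step 7.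

Step 7
Reactants: 10 5-fluoro-7-methoxy-3-[2,4-bis(methoxymethoxy)phenyl]-4H-chromen-4-one; 11 2-methylbut-3-en-2-ol
Product: 12 7-methoxy-3-[2,4-bis(methoxymethoxy)phenyl]-5-[(2-methylbut-3-en-2-yl)oxy]-4H-chromen-4-one
Conditions: 11 (1.5 equiv), KH (1.3 equiv), THF, 0 °C; then 10, THF/DMF, 0 °C → rt
Reagents that add atoms: none
Why: Nucleophilic aromatic substitution (SNAr): C5–F is ortho to C4a and so activated by the peri C4 carbonyl, fluoride is the best leaving group for addition–elimination, and addition of the bulky tertiary alkoxide at C2 of the pyranone should be reversible in the absence of water whereas fluoride loss is not.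

Step 8
Reactants: 12 7-methoxy-3-[2,4-bis(methoxymethoxy)phenyl]-5-[(2-methylbut-3-en-2-yl)oxy]-4H-chromen-4-one
Product: 14 5-hydroxy-7-methoxy-3-[2,4-bis(methoxymethoxy)phenyl]-6-(3-methylbut-2-en-1-yl)-4H-chromen-4-one, via cyclohexadienone 13 (not isolated)
Conditions: PhNEt2, 130 °C
Reagents that add atoms: none
Why: Aromatic Claisen rearrangement ([3,3]-sigmatropic shift) of a 1,1-dimethylallyl aryl ether: C6 is the only free ortho position because C4a is quaternary, allyl inversion turns the tertiary ether carbon into the CMe2 terminus of a prenyl group, and tautomerisation of dienone 13 gives the chelated 5-hydroxyl.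

Step 9
Reactants: 14 5-hydroxy-7-methoxy-3-[2,4-bis(methoxymethoxy)phenyl]-6-(3-methylbut-2-en-1-yl)-4H-chromen-4-one
Product: 15 7-O-methylluteone, 3-(2,4-dihydroxyphenyl)-5-hydroxy-7-methoxy-6-(3-methylbut-2-en-1-yl)-4H-chromen-4-one
Conditions: 3 M aq HCl, MeOH, 50 °C, stopped as soon as 14 is consumed
Reagents that add atoms: none
Why: Acid-catalysed acetal exchange with methanol removes both aryl MOM ethers, while the 7-methyl ether stays and the chelated, weakly nucleophilic 5-hydroxyl should not add to the prenyl alkene during a short exposure.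

**Compound list**

1 | methyl (2,4-dihydroxyphenyl)acetate | COC(=O)Cc1ccc(O)cc1O | starting material
2 | methyl [2,4-bis(methoxymethoxy)phenyl]acetate | COCOc1ccc(CC(=O)OC)c(OCOC)c1 | intermediate
3 | [2,4-bis(methoxymethoxy)phenyl]acetaldehyde | COCOc1ccc(CC=O)c(OCOC)c1 | intermediate
4 | morpholine | C1COCCN1 | starting material
5 | (E)-4-{2-[2,4-bis(methoxymethoxy)phenyl]ethenyl}morpholine | COCOc1ccc(/C=C/N2CCOCC2)c(OCOC)c1 | intermediate
6 | 2,6-difluoro-4-methoxybenzoic acid | COc1cc(F)c(C(=O)O)c(F)c1 | starting material
7 | 2,6-difluoro-4-methoxybenzoyl chloride | COc1cc(F)c(C(Cl)=O)c(F)c1 | intermediate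
8 | (E)-2-[2,4-bis(methoxymethoxy)phenyl]-1-(2,6-difluoro-4-methoxyphenyl)-3-(morpholin-4-yl)prop-2-en-1-one | COc1cc(F)c(C(=O)/C(=C/N2CCOCC2)c2ccc(OCOC)cc2OCOC)c(F)c1 | intermediate
9 | (Z)-2-[2,4-bis(methoxymethoxy)phenyl]-1-(2,6-difluoro-4-methoxyphenyl)-3-hydroxyprop-2-en-1-one | COc1cc(F)c(C(=O)/C(=C\O)c2ccc(OCOC)cc2OCOC)c(F)c1 | intermediate
10 | 5-fluoro-7-methoxy-3-[2,4-bis(methoxymethoxy)phenyl]-4H-chromen-4-one | COc1cc(F)c2c(=O)c(-c3ccc(OCOC)cc3OCOC)coc2c1 | intermediate
11 | 2-methylbut-3-en-2-ol | CC(C)(O)C=C | starting material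
12 | 7-methoxy-3-[2,4-bis(methoxymethoxy)phenyl]-5-[(2-methylbut-3-en-2-yl)oxy]-4H-chromen-4-one | COc1cc(OC(C)(C)C=C)c2c(=O)c(-c3ccc(OCOC)cc3OCOC)coc2c1 | intermediate
13 | 7-methoxy-3-[2,4-bis(methoxymethoxy)phenyl]-6-(3-methylbut-2-en-1-yl)-4H-chromene-4,5(6H)-dione, racemic at C6 | COC1=CC2=C(C(=O)C1CC=C(C)C)C(=O)C(c1ccc(OCOC)cc1OCOC)=CO2 | intermediate
14 | 5-hydroxy-7-methoxy-3-[2,4-bis(methoxymethoxy)phenyl]-6-(3-methylbut-2-en-1-yl)-4H-chromen-4-one | COc1cc2occ(-c3ccc(OCOC)cc3OCOC)c(=O)c2c(O)c1CC=C(C)C | intermediate
15 | 7-O-methylluteone | COc1cc2occ(-c3ccc(O)cc3O)c(=O)c2c(O)c1CC=C(C)C | target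

**Step count and risks**

Total steps: 9. Longest linear sequence: 8 steps (1 → 2 → 3 → 5 → 9 → 10 → 12 → 14 → 15; step 4 lies on the side branch).

Steps most likely to fail:

Step 7. The tertiary alkoxide may add at C2 of the pyranone and open ring C, or substitution at the hindered peri position may be too slow to outrun base-induced decomposition. The fallback sets out from 10 and comes back to the route at 12. The fluoride of 10 is displaced by the sodium salt of 2-(methylsulfonyl)ethanol (NaH, DMF, 0 °C → rt), a primary alkoxide that should react much faster than a tertiary one. The first-formed 7-methoxy-3-[2,4-bis(methoxymethoxy)phenyl]-5-[2-(methylsulfonyl)ethoxy]-4H-chromen-4-one F1 loses methyl vinyl sulfone by E1cB under the same conditions and should give 5-hydroxy-7-methoxy-3-[2,4-bis(methoxymethoxy)phenyl]-4H-chromen-4-one F2. The tertiary ether is then built on oxygen by Tsuji–Trost allylation: F2 is treated with tert-butyl 2-methylbut-3-en-2-yl carbonate F3 (from 11, n-BuLi and Boc2O) and catalytic Pd(PPh3)4 in THF at 0 °C. The phenoxide should attack the more substituted terminus of the 1,1-dimethylallyl palladium intermediate under kinetic control and give 12.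

Step 6. The β-keto aldehyde may lose its formyl carbon by retro-Claisen cleavage before it cyclises, or the substitution may be slow because the di-ortho-substituted aroyl group is twisted out of conjugation with ring A. The fallback sets out from 6 (and uses 5) and comes back at 10. It closes ring C the classical way, at O1–C2 instead of O1–C8a. Acid 6 is heated with benzyl alcohol and NaH in DMF (80–100 °C), where the first alkoxy group deactivates the ring towards a second substitution, to give 2-(benzyloxy)-6-fluoro-4-methoxybenzoic acid F4. (COCl)2 with catalytic DMF converts it into 2-(benzyloxy)-6-fluoro-4-methoxybenzoyl chloride F5, which acylates enamine 5 (Et3N, CH2Cl2) to give (E)-1-[2-(benzyloxy)-6-fluoro-4-methoxyphenyl]-2-[2,4-bis(methoxymethoxy)phenyl]-3-(morpholin-4-yl)prop-2-en-1-one F6. Hydrogenolysis (H2, Pd/C, EtOAc, rt) frees the phenol (E)-2-[2,4-bis(methoxymethoxy)phenyl]-1-(2-fluoro-6-hydroxy-4-methoxyphenyl)-3-(morpholin-4-yl)prop-2-en-1-one F7. On warming in toluene its hydroxyl should add to the enaminone carbon and expel morpholine to give 10.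

Step 5. C-acylation of the enamine by the di-ortho-substituted aroyl chloride may be sluggish, so that enamine hydrolysis or self-condensation takes over, and the acidic hydrolysis may strip a MOM group. The fallback sets out from 2 and comes back at 9. Ester 2 is converted with MeNHOMe·HCl and iPrMgCl (THF, −20 °C) into 2-[2,4-bis(methoxymethoxy)phenyl]-N-methoxy-N-methylacetamide F8. Commercial 3,5-difluoroanisole is lithiated between its two fluorines (n-BuLi, THF, −78 °C) to give (2,6-difluoro-4-methoxyphenyl)lithium F9. Addition of F9 to F8 at −78 °C should give, after work-up, the deoxybenzoin 2-[2,4-bis(methoxymethoxy)phenyl]-1-(2,6-difluoro-4-methoxyphenyl)ethan-1-one F10. Claisen formylation of F10 (ethyl formate, NaH, THF, 0 °C → rt, AcOH quench) then gives 9 without any acidic hydrolysis.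

Further compounds
F1 | step 7 | 7-methoxy-3-[2,4-bis(methoxymethoxy)phenyl]-5-[2-(methylsulfonyl)ethoxy]-4H-chromen-4-one | COc1cc(OCCS(C)(=O)=O)c2c(=O)c(-c3ccc(OCOC)cc3OCOC)coc2c1
F2 | step 7 | 5-hydroxy-7-methoxy-3-[2,4-bis(methoxymethoxy)phenyl]-4H-chromen-4-one | COc1cc(O)c2c(=O)c(-c3ccc(OCOC)cc3OCOC)coc2c1
F3 | step 7 | tert-butyl 2-methylbut-3-en-2-yl carbonate | CC(C)(C)OC(=O)OC(C)(C)C=C
F4 | step 6 | 2-(benzyloxy)-6-fluoro-4-methoxybenzoic acid | COc1cc(F)c(C(=O)O)c(OCc2ccccc2)c1
F5 | step 6 | 2-(benzyloxy)-6-fluoro-4-methoxybenzoyl chloride | COc1cc(F)c(C(Cl)=O)c(OCc2ccccc2)c1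
F6 | step 6 | (E)-1-[2-(benzyloxy)-6-fluoro-4-methoxyphenyl]-2-[2,4-bis(methoxymethoxy)phenyl]-3-(morpholin-4-yl)prop-2-en-1-one | COc1cc(F)c(C(=O)/C(=C/N2CCOCC2)c2ccc(OCOC)cc2OCOC)c(OCc2ccccc2)c1
F7 | step 6 | (E)-2-[2,4-bis(methoxymethoxy)phenyl]-1-(2-fluoro-6-hydroxy-4-methoxyphenyl)-3-(morpholin-4-yl)prop-2-en-1-one | COc1cc(F)c(C(=O)/C(=C/N2CCOCC2)c2ccc(OCOC)cc2OCOC)c(O)c1
F8 | step 5 | 2-[2,4-bis(methoxymethoxy)phenyl]-N-methoxy-N-methylacetamide | COCOc1ccc(CC(=O)N(C)OC)c(OCOC)c1
F9 | step 5 | (2,6-difluoro-4-methoxyphenyl)lithium | [Li]c1c(F)cc(OC)cc1F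
F10 | step 5 | 2-[2,4-bis(methoxymethoxy)phenyl]-1-(2,6-difluoro-4-methoxyphenyl)ethan-1-one | COc1cc(F)c(C(=O)Cc2ccc(OCOC)cc2OCOC)c(F)c1
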